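Readings and results are simulated with constants of no real substance; noise was put on by code.

At the reading after 2.0 h the first question is how much Q is left, so I reckon with the fraction left, one minus D minus E, because the catalyst at 0.25 mM holds far less than the 0.25 M of Q.

| flask | Q | G | Z | temperature | remark | time |
|---|---|---|---|---|---|---|
| birch | 0.25 M | 0.125 M | 0.25 mM | 55 °C | run made earlier |  |
| ash | 0.25 M | 0.125 M | 0.17 mM | 66 °C | run made earlier |  |
| larch | 0.25 M | 0.125 M | 0.38 mM | 55 °C | run made earlier |  |
| dusk | 0.25 M | 0.125 M | 0.25 mM |  | everything together at the start at 40 °C, warmed to 60 °C at 50 min | 2.0 h |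
| dawn | 0.25 M | 0.125 M (in portions, 4, over 50 min) | 0.25 mM | 60 °C | first portion at the start, last at 50 min | 2.0 h |
| spring | 0.25 M (fed, over 50 min) | 0.125 M | 0.25 mM |  | the addition at 40 °C, then warmed to 60 °C; the feed brings no volume worth counting | 2.0 h |
| noon | 0.25 M (fed, over 50 min) | 0.125 M | 0.25 mM | 60 °C | all else is in the flask from the start; the feed brings no volume worth counting | 2.0 h |
| winter | 0.25 M | 0.125 M | 0.25 mM | 60 °C | everything together at the start | 2.0 h |

- birch (time / min: D / %, E / %): 10.0: 10.4, 4.9; 20.0: 18.6, 9.0; 30.0: 23.4, 13.0; 40.0: 27.7, 14.6; 50.0: 31.8, 18.6; 60.0: 35.1, 21.2; 80.0: 37.9, 25.8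
- ash (time / min: D / %, E / %): 10.0: 17.9, 6.9; 15.0: 25.1, 8.6; 20.0: 30.2, 11.4; 30.0: 37.0, 16.3; 50.0: 44.7, 23.3; 80.0: 49.5, 31.3; 120: 52.3, 37.9
- larch (time / min: D / %, E / %): 10.0: 10.3, 7.1; 15.0: 14.3, 9.2; 20.0: 16.5, 12.2; 30.0: 22.3, 17.5; 50.0: 29.2, 26.0; 80.0: 34.7, 34.4; 120: 37.8, 41.1

(readings scatter by 0.5 percentage points)

- a species is counted by the Q in it: one D counts as two
- the numbers in the tables scatter with a standard deviation of 0.5 percentage points
- on the list of suspects stand: L -> J; 2 Q -> D; G + Z -> L; X <-> Z + E; Q + J -> X

- which flask leads in amount of D, in percent of the Q charged ("all alike" within 1.5 percentage points) (dusk / dawn / spring / noon / winter / all alike)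
- how much D is there at the end, in percent of the Q charged: dusk
- how much D is there at the end, in percent of the Q charged: dawn
- how much D is there at the end, in percent of the Q charged: spring
- how much D is there at the end, in percent of the Q charged: noon
- how much D is there at the end, in percent of the Q charged: winter

For a purely second-order loss the reciprocal of the fraction left climbs linearly, so the mean of its square from the start equals the fraction at that moment. The D coefficient is then D divided by time and by fraction left, an approximation while E runs beside it. At 30.0 min birch gives 0.0123 /min and larch 0.0123 /min, a match with Z at 0.25 mM and 0.38 mM, so I take D as made without catalyst. Ash gives 0.0264 /min at 66 °C, and interpolating the logarithm gives 0.0174 /min at 60 °C.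

I treat E as pseudo-first-order in Q and use the mean fraction, halfway between one and the fraction left. That gives 0.00530 /min in birch, 0.00728 /min in larch and 0.00741 /min in ash. Scaling ash in simple proportion to Z and interpolating gives 0.00735 /min. The selectivity factor, D growth over E growth, is then the fraction left divided by 42.3%, the ratio of the E and D coefficients. Both terms integrate in closed form, so for winter I get 17.3% of Q left and 45.9% of D.

The weak link is that proportion, since larch against birch shows E rising with Z to the power 0.760. Leaving ash unscaled, which is power zero, gives an E coefficient of 0.00617 /min, a ratio of 35.5%, 19.3% of Q left in winter and 48.6% of D, so my two ends for winter stand at 45.9% and 48.6%. The power read from larch and birch lies about a quarter of the way down from one to zero, so I commit to 46.5% of D in winter, above the forecast's 43%. The balance concentration, the concentration of Q at which D and E grow equally, is the proportional ratio times the charge, 0.106 M.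

The forecast gives 42% for dusk, 44.5% for dawn, 39% for spring and 36% for noon, and names dawn as the leader, noting “Feeding Q keeps it low and suppresses D”.

The flasks give 42.7% of D in dusk, 49.2% in dawn, 39.7% in spring, 36.8% in noon and 44.7% in winter, so dawn leads.

    L → J (k = 0.360 /s, Ea = 93.0 kJ/mol)
    2 Q → D (k = 5.70 × 10⁻⁴ /M/s, Ea = 60.0 kJ/mol)
    G + Z → L (k = 3.30 /M/s, Ea = 60.0 kJ/mol)
    X ⇌ Z + E (K = 0.0680 M, k = 2.50 /s, Ea = 65.0 kJ/mol, ΔH = 16.0 kJ/mol)
    Q + J → X (k = 1.50 /M/s, Ea = 44.0 kJ/mol)
    (constants at 60 °C)

A reading of noon at 80 min finds Q at 41.3% of the charge, about the balance point of 42.3%, with D at 29.4% and E at 29.2%, level. A neighbouring flask like noon, charged with 0.062 M of Q, below the balance concentration of 0.106 M, ends with E at 75.7% of its Q and D at 7.79%.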